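**Assumption:** the target has no stereogenic centre (it is achiral; the only alkene geometry is fixed by the chromene ring), so no enantiocontrol is needed.

## Retrosynthetic overview
1. Kuwanon A ⇐ its tris-MOM ether by global acetal cleavage.
2. C ring (pyranone) ⇐ one radical annulation: an aroyl radical from 2,4,6-tris(MOM-oxy)benzoic acid adds to an aryl–prenyl alkyne (C3–C4 bond), and the resulting vinyl radical closes onto an ortho-OMOM oxygen (O1–C2 bond, MOM lost).
3. Aryl–prenyl alkyne ⇐ chromene-8-carbaldehyde (alkyne homologation, then Cu-mediated prenylation); chromene ring ⇐ propargyl-ether Claisen on 2-hydroxy-4-(MOM-oxy)benzaldehyde, itself from resorcinol.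
4. A-ring acid ⇐ resorcinol: MOM protection, meta C–H borylation/oxidation, MOM protection, ortho-lithiation/CO2.
5. Ring order: B-ring pyran first (on a resorcinol-derived arene), then the C ring fused onto the pre-formed A ring in the key step. Compound numbers follow the forward sequence below.

## Route

**Step 1**
Reactants: 1 resorcinol
Product: 2 1,3-bis(methoxymethoxy)benzene
Conditions: MOMCl (2.4 equiv), i-Pr2NEt, CH2Cl2, 0 °C → rt
Reagents that add atoms: chloromethyl methyl ether, COCCl
Why: Williamson-type O-alkylation (MOM protection) masks both phenols for the borylation and lithiation steps.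

**Step 2**
Reactants: 2 1,3-bis(methoxymethoxy)benzene
Product: 3 3,5-bis(methoxymethoxy)phenol
Conditions: [Ir(OMe)(cod)]2 (1.5 mol%), dtbpy (3 mol%), B2pin2 (0.7 equiv), THF, 80 °C; then aq. NaOH/H2O2, 0 °C → rt
Reagents that add atoms: hydrogen peroxide, OO (B2pin2 is only transient)
Why: Sterically controlled Ir-catalysed C–H borylation (Hartwig–Miyaura type) occurs only at C5, the one C–H not ortho to an OMOM group, and boronate oxidation gives the phloroglucinol oxygenation pattern.

**Step 3**
Reactants: 3 3,5-bis(methoxymethoxy)phenol
Product: 4 1,3,5-tris(methoxymethoxy)benzene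
Conditions: NaH, MOMCl, DMF, 0 °C → rt
Reagents that add atoms: chloromethyl methyl ether, COCCl
Why: Phenoxide O-alkylation (MOM protection) gives a C3-symmetric arene with three equivalent C–H positions, so the next step has no regiochemical issue.

**Step 4**
Reactants: 4 1,3,5-tris(methoxymethoxy)benzene
Product: 5 2,4,6-tris(methoxymethoxy)benzoic acid
Conditions: n-BuLi, TMEDA, THF, 0 °C; CO2, −78 °C → rt; cold aq. NaH2PO4 work-up (pH ≈ 4)
Reagents that add atoms: carbon dioxide, O=C=O
Why: Directed ortho-metalation between two OMOM groups followed by carboxylation of the aryllithium; the buffered work-up preserves the acetals.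

**Step 5**
Reactants: 1 resorcinol
Product: 6 2,4-dihydroxybenzaldehyde
Conditions: POCl3, DMF, MeCN, −15 °C → rt; then H2O, 50 °C
Reagents that add atoms: N,N-dimethylformamide, CN(C)C=O (formyl carbon); water, O (carbonyl oxygen on iminium hydrolysis)
Why: Vilsmeier–Haack formylation at C4 of resorcinol (para to one OH, ortho to the other) sets the 1,2,4-pattern of the B ring.

**Step 6**
Reactants: 6 2,4-dihydroxybenzaldehyde
Product: 7 2-hydroxy-4-(methoxymethoxy)benzaldehyde
Conditions: MOMCl (1.05 equiv), K2CO3, acetone, 0 °C → rt
Reagents that add atoms: chloromethyl methyl ether, COCCl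
Why: Selective O-alkylation: the 2-OH is tied up in a hydrogen bond to the aldehyde, so only the 4-OH reacts.

**Step 7**
Reactants: 7 2-hydroxy-4-(methoxymethoxy)benzaldehyde; 8 3-chloro-3-methylbut-1-yne
Product: 9 5-(methoxymethoxy)-2,2-dimethyl-2H-chromene-8-carbaldehyde
Conditions: K2CO3, KI, CuI (5 mol%), DMF, 65 °C; then 140 °C (one pot)
Reagents that add atoms: none (all added atoms come from reactant 8)
Why: O-propargylation of the phenoxide, then aromatic propargyl Claisen rearrangement to the only free ortho carbon (C3), 1,5-H shift and oxa-6π electrocyclisation give the chromene with the pyran oxygen ortho to the formyl group.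

**Step 8**
Reactants: 9 5-(methoxymethoxy)-2,2-dimethyl-2H-chromene-8-carbaldehyde
Product: 10 8-ethynyl-5-(methoxymethoxy)-2,2-dimethyl-2H-chromene
Conditions: dimethyl (1-diazo-2-oxopropyl)phosphonate, K2CO3, MeOH, rt
Reagents that add atoms: Ohira–Bestmann reagent, COP(=O)(OC)C(=[N+]=[N-])C(C)=O (supplies one carbon)
Why: Seyferth–Gilbert homologation (Ohira–Bestmann variant) converts ArCHO to ArC≡CH under mild carbonate conditions that leave the MOM ether and chromene untouched.

**Step 9**
Reactants: 10 8-ethynyl-5-(methoxymethoxy)-2,2-dimethyl-2H-chromene; 11 prenyl bromide (1-bromo-3-methylbut-2-ene)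
Product: 12 5-(methoxymethoxy)-2,2-dimethyl-8-(5-methylhex-4-en-1-yn-1-yl)-2H-chromene
Conditions: CuI (10 mol%), K2CO3, n-Bu4NI, DMF, rt
Reagents that add atoms: none (all added atoms come from reactant 11)
Why: Copper-acetylide allylation of the terminal alkyne at the primary carbon of the allylic bromide (SN2 mode) gives the linear, prenyl-type 1,4-enyne.

**Step 10 (key step)**
Reactants: 5 2,4,6-tris(methoxymethoxy)benzoic acid (2 equiv); 12 5-(methoxymethoxy)-2,2-dimethyl-8-(5-methylhex-4-en-1-yn-1-yl)-2H-chromene
Product: 13 5,7-bis(methoxymethoxy)-2-[5-(methoxymethoxy)-2,2-dimethyl-2H-chromen-8-yl]-3-(3-methylbut-2-en-1-yl)-4H-chromen-4-one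
Conditions: dimethyl dicarbonate (3 equiv), 2,6-lutidine, fac-Ir(ppy)3 (2 mol%), DMA, blue LEDs (450 nm), rt, Ar
Reagents that add atoms: none
Why: Proposed new method: the in-situ mixed carbonic anhydride of 5 is reduced by excited Ir(ppy)3 to the 2,4,6-tris(MOM-oxy)benzoyl radical, which adds to the alkyl-bearing alkyne carbon of 12 (forming C3–C4 and an aryl-stabilised vinyl radical at C2); because both ortho carbons of the aroyl ring are blocked, indenone closure is impossible and the vinyl radical (or the vinyl cation after oxidation by Ir(IV)) is captured 6-endo by an ortho-OMOM oxygen, which sheds MOM as MeOCH2+ (ending as CH2(OMe)2) and closes a redox-neutral cycle; the closest known reactions are photoredox acyl-radical generation from carboxylic acids with dimethyl dicarbonate, aroyl-radical/alkyne annulations to indenones, and radical or ICl-type dealkylative cyclisations of 2-methoxyaryl ynones to 3-substituted chromones.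

**Step 11**
Reactants: 13 tris-MOM kuwanon A
Product: 14 kuwanon A
Conditions: 3 M aq. HCl/MeOH (1:5), 40 °C
Reagents that add atoms: none
Why: Acid-catalysed acetal hydrolysis removes all three MOM groups under dilute conditions that the prenyl and 2,2-dimethylchromene units tolerate; no stereocentre is created.

## Compound list
1 | resorcinol | Oc1cccc(O)c1 | starting material
2 | 1,3-bis(methoxymethoxy)benzene | COCOc1cccc(OCOC)c1 | intermediate
3 | 3,5-bis(methoxymethoxy)phenol | COCOc1cc(O)cc(OCOC)c1 | intermediate
4 | 1,3,5-tris(methoxymethoxy)benzene | COCOc1cc(OCOC)cc(OCOC)c1 | intermediate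
5 | 2,4,6-tris(methoxymethoxy)benzoic acid | COCOc1cc(OCOC)c(C(=O)O)c(OCOC)c1 | intermediate
6 | 2,4-dihydroxybenzaldehyde | O=Cc1ccc(O)cc1O | intermediate
7 | 2-hydroxy-4-(methoxymethoxy)benzaldehyde | COCOc1ccc(C=O)c(O)c1 | intermediate
8 | 3-chloro-3-methylbut-1-yne | C#CC(C)(C)Cl | starting material
9 | 5-(methoxymethoxy)-2,2-dimethyl-2H-chromene-8-carbaldehyde | COCOc1ccc(C=O)c2OC(C)(C)C=Cc12 | intermediate
10 | 8-ethynyl-5-(methoxymethoxy)-2,2-dimethyl-2H-chromene | COCOc1ccc(C#C)c2OC(C)(C)C=Cc12 | intermediate
11 | prenyl bromide (1-bromo-3-methylbut-2-ene) | CC(C)=CCBr | starting material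
12 | 5-(methoxymethoxy)-2,2-dimethyl-8-(5-methylhex-4-en-1-yn-1-yl)-2H-chromene | COCOc1ccc(C#CCC=C(C)C)c2OC(C)(C)C=Cc12 | intermediate
13 | 5,7-bis(methoxymethoxy)-2-[5-(methoxymethoxy)-2,2-dimethyl-2H-chromen-8-yl]-3-(3-methylbut-2-en-1-yl)-4H-chromen-4-one | CC(C)=CCc1c(-c2ccc(OCOC)c3c2OC(C)(C)C=C3)oc2cc(OCOC)cc(OCOC)c2c1=O | intermediate
14 | kuwanon A | CC(C)=CCc1c(-c2ccc(O)c3c2OC(C)(C)C=C3)oc2cc(O)cc(O)c2c1=O | target

## Summary
Total steps: 11 (convergent). Longest linear sequence: 7 (steps 5 → 6 → 7 → 8 → 9 → 10 → 11).

Steps most likely to fail: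
1. **Step 10.** Electron transfer to the hindered, electron-rich mixed anhydride may be slow; the aroyl radical may add to the chromene or prenyl C=C instead of the alkyne; the vinyl radical may be reduced to the chalcone instead of closing. Fallback: move the radical C–C event to a 1,3-diketone. Convert 9 to its methyl ketone (MeMgBr, then MnO2), Claisen-condense its lithium enolate with the imidazolide of 5, C-prenylate the diketone by Mn(OAc)3-mediated radical addition to trimethyl(2-methylbut-3-en-2-yl)silane, then cyclodehydrate and deprotect with HCl/MeOH.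
2. **Step 7.** O-alkylation of the chelated phenol by a tertiary propargylic chloride and the subsequent Claisen rearrangement may be low-yielding. Fallback: direct chromenylation of 7 with 3-methylbut-2-enal (EDDA, toluene, reflux; aldol-type ortho-alkylation then oxa-6π electrocyclisation), which avoids the hindered ether altogether.
3. **Step 9.** SN2′ attack would give the 1,1-dimethylallyl isomer, and base could isomerise the skipped enyne. Fallback: Corey–Fuchs olefination of 9 (CBr4/PPh3), then n-BuLi to the lithium acetylide and CuBr·SMe2-mediated trapping with 11 in the same pot, replacing steps 8–9 and avoiding carbonate/DMF.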